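**Assumption:** (+)-podocarpic acid (normal-series labdane/podocarpane with the axial C19 acid), chloroprene (as a stabilised solution) and (E)-4-acetoxycinnamic acid are purchased. The C9 side chain ends up equatorial (9α-H), as in the target.

## Retrosynthetic overview
1. The target comes from C19 acylation with a protected p-coumaric acid, applied to the 8α-hydroxy-diene-19-ol **10**.
2. The C12–C13 bond of the 2-substituted butadiene is made by photoredox/Ni decarboxylative coupling of the C13 acid (as a redox-active ester) with chloroprene.
3. The 8α-OH/8β-Me pair comes from HAT hydration of an 8(17)-alkene, which comes from Wittig methylenation of an 8-ketone. That ketone arises by ozonolytic opening of ring C of the Birch product of podocarpic acid.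
4. No ring is formed. Rings A/B, with C4 (axial CH2O, from the axial C19 acid), C5 and C10, are carried intact from podocarpic acid, and ring C is opened.

## Route

**Step 1**
Reactants: **1** (+)-podocarpic acid
Product: **2** methyl O-methylpodocarpate
Conditions: MeI, K2CO3, DMF, rt
Reagents that add atoms: MeI (CI)
Why: Williamson/SN2 O-methylation of the carboxylate and phenolate; no stereocentre is touched.

**Step 2**
Reactants: **2**
Product: **3** methyl 13-oxopodocarp-8(14)-en-19-oate
Conditions: Li, NH3(l)/THF, t-BuOH, −78 → −33 °C; then 3 M HCl, MeOH/THF, 65 °C (the enol ether is not isolated)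
Reagents that add atoms: water (O), which becomes the ketone oxygen
Why: Birch reduction gives the 13-methoxy-diene enol ether, and acid hydrolysis and conjugation give the Δ8(14)-13-one. The new C9 stereocentre is set by axial protonation of the dienol, giving the thermodynamic 9α-H, and the hindered axial methyl ester survives.

**Step 3**
Reactants: **3**
Product: **4** 8-oxo-14,15,16,17-tetranorlabdane-13,19-dioic acid 19-methyl ester
Conditions: O3, CH2Cl2/MeOH, −78 °C; then 30% H2O2, HCO2H, rt
Reagents that add atoms: O3 (O=[O+][O-]); H2O2 (OO)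
Why: Ozonolytic cleavage of the enone C8=C14 is the same reaction as the Δ4-3-keto-steroid to 4-nor-3,5-seco-acid cleavage. It gives the C8 ketone, and the α-keto acid loses C14 as CO2 to leave the C13 carboxylic acid; C9 stays equatorial.

**Step 4**
Reactants: **4**
Product: **5** 14,15,16-trinorlabd-8(17)-ene-13,19-dioic acid 19-methyl ester
Conditions: Ph3P+CH3 Br−, KOt-Bu (4 equiv), THF/toluene, 0 °C → 65 °C
Reagents that add atoms: Ph3P=CH2 (C=P(c1ccccc1)(c1ccccc1)c1ccccc1), which supplies C17
Why: Wittig methylenation of the C8 ketone; no stereocentre is created, and the base keeps C9 in its equatorial, thermodynamic configuration.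

**Step 5**
Reactants: **5**
Product: **6** 8α-hydroxy-14,15,16-trinorlabdane-13,19-dioic acid 19-methyl ester
Conditions: Co(acac)2 (5 mol %), PhSiH3, O2 (1 atm), i-PrOH, rt
Reagents that add atoms: O2 (O=O)
Why: Mukaiyama–Inoki hydration (Co–H HAT, then O2 trapping) gives the tertiary C8 radical. O2 attacks from the α-face because the β-face is blocked by the syn-axial C20 methyl, giving 8α-OH and the axial 8β-Me.

**Step 6**
Reactants: **6**
Product: **7** N-hydroxyphthalimide ester of the C13 acid
Conditions: N-hydroxyphthalimide, DIC, cat. DMAP, CH2Cl2, 0 °C → rt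
Reagents that add atoms: N-hydroxyphthalimide (O=C1c2ccccc2C(=O)N1O)
Why: Steglich-type activation occurs chemoselectively at the unhindered C13 acid; the axial C19 ester and the tertiary 8-OH are inert, and no stereocentre is affected.

**Step 7**
Reactants: **7**; **8** 2-chloro-1,3-butadiene
Product: **9** methyl 8α-hydroxylabda-13(16),14-dien-19-oate
Conditions: **8** (3 equiv), NiBr2·diglyme (10 mol %), 4,4′-di-t-Bu-bipyridine (12 mol %), 4CzIPN (2 mol %), Hantzsch ester (1.5 equiv), DMA, 450 nm blue LEDs, 25 °C, 16 h
Reagents that add atoms: none (the C4 unit comes from reactant **8**)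
Why: Key photochemical step; it forms the C12–C13 bond and makes no new stereocentre. Proposed new method: reductive quenching of the excited photocatalyst by Hantzsch ester gives a strongly reducing species that fragments the redox-active ester to the primary C12 radical, CO2 and phthalimide anion. Ni(0) inserts into the conjugation-activated C–Cl bond of chloroprene, the radical is captured, and C(sp3)–C(sp2) reductive elimination gives the 2-alkyl-1,3-diene. The closest known reaction is Ni/photoredox decarboxylative alkenylation of alkyl NHPI esters with vinyl halides, here extended to a 2-halo-1,3-diene.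

**Step 8**
Reactants: **9**
Product: **10** labda-13(16),14-diene-8α,19-diol
Conditions: LiAlH4, THF, reflux, 2 h
Reagents that add atoms: none
Why: Hydride reduction of the hindered axial methyl ester to the primary alcohol; the diene and the tertiary alcohol are unaffected and C4 is untouched.

**Step 9**
Reactants: **10**; **11** (E)-4-acetoxycinnamic acid
Product: **12** 8α-hydroxylabda-13(16),14-dien-19-yl (E)-4-acetoxycinnamate
Conditions: EDC·HCl, DMAP, CH2Cl2, rt
Reagents that add atoms: none (the cinnamoyl unit comes from reactant **11**)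
Why: Steglich esterification acylates the primary C19 alcohol and not the tertiary 8α-OH; the acetate protects the phenol.

**Step 10**
Reactants: **12**
Product: **13** target, 8α-hydroxylabda-13(16),14-dien-19-yl (E)-p-hydroxycinnamate
Conditions: N2H4·AcOH, DMF, rt, 1 h
Reagents that add atoms: none
Why: Aminolysis selectively cleaves the labile phenolic acetate and leaves the hindered alkyl cinnamate and the tertiary alcohol intact.

## Compound list
1 | (+)-podocarpic acid | OC(=O)[C@@]1(C)CCC[C@]2(C)c3ccc(O)cc3CC[C@@H]12 | starting material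
2 | methyl O-methylpodocarpate | COC(=O)[C@@]1(C)CCC[C@]2(C)c3ccc(OC)cc3CC[C@@H]12 | intermediate
3 | methyl 13-oxopodocarp-8(14)-en-19-oate | COC(=O)[C@@]1(C)CCC[C@]2(C)[C@H]3CCC(=O)C=C3CC[C@@H]12 | intermediate
4 | 8-oxo-14,15,16,17-tetranorlabdane-13,19-dioic acid 19-methyl ester | OC(=O)CC[C@@H]1[C@@]2(C)CCC[C@](C)(C(=O)OC)[C@@H]2CCC1=O | intermediate
5 | 14,15,16-trinorlabd-8(17)-ene-13,19-dioic acid 19-methyl ester | OC(=O)CC[C@@H]1[C@@]2(C)CCC[C@](C)(C(=O)OC)[C@@H]2CCC1=C | intermediate
6 | 8α-hydroxy-14,15,16-trinorlabdane-13,19-dioic acid 19-methyl ester | OC(=O)CC[C@@H]1[C@@]2(C)CCC[C@](C)(C(=O)OC)[C@@H]2CC[C@@]1(C)O | intermediate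
7 | NHPI ester of 6 (C13) | O=C1c2ccccc2C(=O)N1OC(=O)CC[C@@H]3[C@@]4(C)CCC[C@](C)(C(=O)OC)[C@@H]4CC[C@@]3(C)O | intermediate
8 | 2-chloro-1,3-butadiene (chloroprene) | C=CC(Cl)=C | starting material
9 | methyl 8α-hydroxylabda-13(16),14-dien-19-oate | C=CC(=C)CC[C@@H]1[C@@]2(C)CCC[C@](C)(C(=O)OC)[C@@H]2CC[C@@]1(C)O | intermediate
10 | labda-13(16),14-diene-8α,19-diol | C=CC(=C)CC[C@@H]1[C@@]2(C)CCC[C@](C)(CO)[C@@H]2CC[C@@]1(C)O | intermediate
11 | (E)-4-acetoxycinnamic acid | CC(=O)Oc1ccc(/C=C/C(=O)O)cc1 | starting material
12 | 8α-hydroxylabda-13(16),14-dien-19-yl (E)-4-acetoxycinnamate | C=CC(=C)CC[C@@H]1[C@@]2(C)CCC[C@](C)(COC(=O)/C=C/c3ccc(OC(C)=O)cc3)[C@@H]2CC[C@@]1(C)O | intermediate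
13 | 8α-hydroxylabda-13(16),14-dien-19-yl (E)-p-hydroxycinnamate | C=CC(=C)CC[C@@H]1[C@@]2(C)CCC[C@](C)(COC(=O)/C=C/c3ccc(O)cc3)[C@@H]2CC[C@@]1(C)O | target

## Totals
Total steps: 10. Longest linear sequence: 10 (from **1**).

## Three steps most likely to fail
1. **Step 7 (proposed new step).** Risks are radical oligomerisation of chloroprene and 1,5-HAT of the primary C12 radical from C20/C17.
   - Fallback (known chemistry): convert **6** to its Weinreb amide, add vinylMgBr to give the C13 vinyl ketone, and methylenate (Tebbe or Lombardo) to give **9**.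
2. **Step 5 (C8 stereocontrol of the HAT hydration).** It may give a mixture of 8α- and 8β-alcohols.
   - Fallback: esterify the C13 acid of **5** to the methyl ester, epoxidise the exocyclic alkene from the α-face (mCPBA), open the epoxide at C17 with LiEt3BH to give the 8α-OH/8β-Me, and selectively hydrolyse the C13 ester.
3. **Step 3 (enone ozonolysis and decarboxylation).** Over-oxidation or poor yield is possible.
   - Fallback: epoxidise the enone (H2O2, NaOH) and run Eschenmoser–Tanabe fragmentation (TsNHNH2) to give the 8-ketone with a C13≡C14 terminal alkyne. Then apply Steps 4–5, and use Grubbs-II ethylene–alkyne cross-metathesis to build the 13(16),14-diene in place of Steps 6–7.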